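We cannot charge more D to make more G without giving every J.G more D to react with, since D feeds step 4 and also takes up J.G in step 2.

    J + G → J.G (k1 = 1.08 M⁻¹ s⁻¹)
    D + J.G → D.J.G (k2 = 0.375 M⁻¹ s⁻¹)
    L ⇌ J (K3 = 0.812, k3 = 0.0192 s⁻¹)
    D → G (k4 = 0.0313 s⁻¹)

| flask | L | D | time |
|---|---|---|---|
| alder | 43 mM | 15.0 mM | 30 s |
| larch | 43 mM | 50.0 mM | 30 s |
| maple | 43 mM | 150 mM | 30 s |
| oak | 43 mM | 400 mM | 30 s |
| ash | 43 mM | 1200 mM | 30 s |

- amount of J.G at the end, in percent of the L charged for alder, larch, maple, oak, ash, in this order
- how that number moves from the first to the last of them (rises, then falls / falls all the way / hardly changes / falls, then rises / rises all the way)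

- "hardly changes" means that all values lie within two and a half points (for a concentration: within two and a half percent of the largest)
- run time (alder): 30 s

For whoever takes over the bench: each flask holds L passing into J while D passes into G, and J and G join to J.G. When you come at the end of the run, we expect step 4 alone, with its half-life of 22 s, to have left 39.1% of the charged D, and the forward step alone to have left 56.2% of L.

Do not expect each further charge of D to raise the yield of J.G. Step 4 is first order, so the D that a J.G meets over the run grows in proportion to the charge. We therefore define the burn charge, the charge of D at which a J.G present from the start has suffered one e-fold of loss through step 2 by the end of the run: 137 mM.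

On a logarithmic scale, alder stands 0.961 decades below it and ash 0.942 decades above. J.G made late meets less D than this, so we commit to a rise and then a fall, with the top somewhat above the burn charge, between maple and oak.

The forecast gives 3.5%, 9.8%, 18%, 14.5% and 6.5%, so rises, then falls, holding that “the same reagent consumes J.G”. It puts the peak near 150 mM, at maple, which is lower than our placing.

The simulation gives 3.42%, 9.56%, 17.6%, 16.4% and 6.31%, so rises, then falls, and the row turns at a reading of 230 mM, which is 1.66 burn charges. In alder, at 0.109 of the burn charge, the half-life of J.G by step 2 at the charged D is 120 s, longer than the run of 30 s, and at the end D.J.G stands at 0.0867% of the L charged beside J.G at 3.42%. In oak, at 2.92 burn charges, D.J.G stands at 18.1% beside J.G at 16.4% after 30.0 s.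

All constants belong to no real substance; the rest is arithmetic.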